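**Retrosynthetic overview**
- The naphthazarin is unmasked last from a 1,4,5,8-tetramethoxynaphthalene (two oxidative demethylations, one reduction); the (Z)-2-methylbut-2-enoate is put on the tertiary alkoxide just before.
- The (R)-tertiary cyclobutanol comes from its racemate by resolution on a chiral stationary phase; no reagent-controlled step sets this centre.
- The cyclobutane is the only ring built (the naphthalene is bought): its C1–CH2 bond is closed by iodine–lithium exchange and intramolecular addition in a γ-iodo ketone ArCO–CMe2–CH2CH2I.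
- Key C–C bond: ArCH(OH)–CMe2, made by intermolecular zinc-mediated prenylation (γ-attack) of the aryl aldehyde with prenyl bromide, which brings in all five side-chain carbons; oxidation, hydroboration and iodination then give the iodo ketone.
- The aryl aldehyde comes from Vilsmeier formylation of 1,4,5,8-tetramethoxynaphthalene, itself made from 1,5-dimethoxynaphthalene (bromination, methoxylation).

Assumption: the two naphthazarin tautomers (side chain on the quinone ring or on the dihydroxybenzene ring) interconvert freely and are one compound; the stereocentre is (R) and the ester is the Z (angelate) isomer.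

**Route**

Step 1
Reactants: 1 1,5-dimethoxynaphthalene
Product: 2 4,8-dibromo-1,5-dimethoxynaphthalene
Conditions: NBS (2.1 equiv), MeCN, rt
Reagents that add atoms: N-bromosuccinimide BrN1C(=O)CCC1=O
Why: Electrophilic aromatic bromination, in which each methoxy group directs para within its own ring, so the 4,8-dibromide forms cleanly.

Step 2
Reactants: 2 4,8-dibromo-1,5-dimethoxynaphthalene
Product: 3 1,4,5,8-tetramethoxynaphthalene
Conditions: NaOMe (excess), CuI (0.3 equiv), MeOH/DMF, reflux
Reagents that add atoms: sodium methoxide [Na+].[O-]C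
Why: Copper-catalysed Ullmann-type methoxylation replaces both aryl bromides by methoxide.

Step 3
Reactants: 3 1,4,5,8-tetramethoxynaphthalene
Product: 5 1,4,5,8-tetramethoxynaphthalene-2-carbaldehyde, via aryl iminium dichlorophosphate 4 (not isolated)
Conditions: POCl3, DMF, 0 to 80 °C; then ice-water
Reagents that add atoms: N,N-dimethylformamide CN(C)C=O (formyl carbon); water O (carbonyl oxygen)
Why: Vilsmeier–Haack formylation of the electron-rich arene at one of its four equivalent free positions; the formyl group deactivates against a second attack and the iminium salt is hydrolysed on work-up.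

Step 4
Reactants: 5 1,4,5,8-tetramethoxynaphthalene-2-carbaldehyde; 6 prenyl bromide (1-bromo-3-methylbut-2-ene)
Product: 8 (±)-2,2-dimethyl-1-(1,4,5,8-tetramethoxynaphthalen-2-yl)but-3-en-1-ol, via prenylzinc bromide 7 (not isolated)
Conditions: Zn dust, THF, 0 °C to rt; then aq NH4Cl
Reagents that add atoms: 6 prenyl bromide CC(C)=CCBr
Why: Barbier-type carbonyl allylation (prenylation) in which the allylic zinc reagent adds through a six-membered cyclic transition state with allylic transposition, so its γ-carbon forms the hindered carbinol–CMe2 bond; the carbinol centre is racemic and is erased in step 5.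

Step 5
Reactants: 8 (±)-2,2-dimethyl-1-(1,4,5,8-tetramethoxynaphthalen-2-yl)but-3-en-1-ol
Product: 9 2,2-dimethyl-1-(1,4,5,8-tetramethoxynaphthalen-2-yl)but-3-en-1-one
Conditions: Dess–Martin periodinane, CH2Cl2, 0 °C to rt
Reagents that add atoms: none
Why: Dess–Martin oxidation turns the hindered benzylic alcohol into a non-enolisable ketone under conditions that leave the electron-rich arene and the vinyl group alone.

Step 6
Reactants: 9 2,2-dimethyl-1-(1,4,5,8-tetramethoxynaphthalen-2-yl)but-3-en-1-one
Product: 11 4-hydroxy-2,2-dimethyl-1-(1,4,5,8-tetramethoxynaphthalen-2-yl)butan-1-one, via B-alkyl-9-BBN adduct 10 (not isolated)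
Conditions: 9-BBN (1.3 equiv), THF, 0 °C to rt; then NaOH, H2O2, 0 °C
Reagents that add atoms: hydrogen peroxide OO
Why: Anti-Markovnikov hydroboration–oxidation, in which the bulky borane should take the terminal vinyl carbon faster than it reduces the shielded aryl tert-alkyl ketone.

Step 7
Reactants: 11 4-hydroxy-2,2-dimethyl-1-(1,4,5,8-tetramethoxynaphthalen-2-yl)butan-1-one
Product: 12 4-iodo-2,2-dimethyl-1-(1,4,5,8-tetramethoxynaphthalen-2-yl)butan-1-one
Conditions: PPh3, I2, imidazole (premixed), CH2Cl2, 0 °C to rt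
Reagents that add atoms: iodine II
Why: Appel reaction, in which the primary alcohol is activated as an alkoxyphosphonium ion and displaced by iodide in an SN2 step at an unhindered carbon; premixing leaves no free iodine near the arene.

Step 8
Reactants: 12 4-iodo-2,2-dimethyl-1-(1,4,5,8-tetramethoxynaphthalen-2-yl)butan-1-one
Product: 14 (±)-2,2-dimethyl-1-(1,4,5,8-tetramethoxynaphthalen-2-yl)cyclobutan-1-ol, via primary alkyllithium 13 (not isolated)
Conditions: t-BuLi (2.2 equiv), Et2O/pentane, −78 °C, then to 0 °C; H2O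
Reagents that add atoms: none
Why: Iodine–lithium exchange followed by intramolecular 1,2-addition (4-exo-trig Barbier-type cyclisation), helped by a shielded ketone with no α-hydrogen and by the gem-dimethyl group; the quaternary carbinol centre forms as a racemate.

Step 9
Reactants: 14 (±)-2,2-dimethyl-1-(1,4,5,8-tetramethoxynaphthalen-2-yl)cyclobutan-1-ol
Product: 15 (R)-2,2-dimethyl-1-(1,4,5,8-tetramethoxynaphthalen-2-yl)cyclobutan-1-ol
Conditions: preparative SFC, amylose tris(3,5-dimethylphenylcarbamate) phase (Chiralpak AD-H), CO2/MeOH, 35 °C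
Reagents that add atoms: none
Why: Resolution by chromatography on a chiral stationary phase separates the enantiomers and the (R)-enantiomer (configuration assigned by X-ray or VCD) is kept, which sets the only stereocentre of the target.

Step 10
Reactants: 15 (R)-2,2-dimethyl-1-(1,4,5,8-tetramethoxynaphthalen-2-yl)cyclobutan-1-ol; 16 angelic anhydride [(Z)-2-methylbut-2-enoic anhydride]
Product: 18 (R)-2,2-dimethyl-1-(1,4,5,8-tetramethoxynaphthalen-2-yl)cyclobutyl (Z)-2-methylbut-2-enoate, via potassium alkoxide 17 (not isolated)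
Conditions: KN(SiMe3)2 (1.2 equiv), THF, −78 °C; then 16, −78 to 0 °C
Reagents that add atoms: 16 angelic anhydride C/C=C(/C)C(=O)OC(=O)/C(C)=C\C
Why: Nucleophilic acyl substitution by a pre-formed alkoxide, reactive enough for the hindered tertiary centre and cold enough to keep the Z geometry; the C–O bond at the stereocentre is untouched, so configuration is retained.

Step 11
Reactants: 18 (R)-2,2-dimethyl-1-(1,4,5,8-tetramethoxynaphthalen-2-yl)cyclobutyl (Z)-2-methylbut-2-enoate
Product: 22 (R)-1-(5,8-dihydroxy-1,4-dioxo-1,4-dihydronaphthalen-2-yl)-2,2-dimethylcyclobutyl (Z)-2-methylbut-2-enoate, via benzo-substituted dimethoxyquinone 19 (not isolated), via quinone-substituted dimethoxyquinone 20 (not isolated), via naphthodiquinone 21 (not isolated)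
Conditions: (NH4)2Ce(NO3)6 (2.5 equiv), MeCN/H2O, 0 °C, 15 min; extractive work-up, crude used directly; AgO, 6 M HNO3, acetone, rt, 10 min; then aq Na2S2O4
Reagents that add atoms: water O
Why: Oxidative demethylation of the two para-dimethoxy rings in turn, then reduction of the diquinone to the naphthazarin; both regioisomeric monoquinones converge on one product and the quaternary stereocentre and the Z-alkene are not involved.

**Compound list**
1 | 1,5-dimethoxynaphthalene | COc1cccc2c(OC)cccc12 | starting material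
2 | 4,8-dibromo-1,5-dimethoxynaphthalene | COc1ccc(Br)c2c(OC)ccc(Br)c12 | intermediate
3 | 1,4,5,8-tetramethoxynaphthalene | COc1ccc(OC)c2c(OC)ccc(OC)c12 | intermediate
4 | N,N-dimethyl-(1,4,5,8-tetramethoxynaphthalen-2-yl)methaniminium dichlorophosphate | C[N+](C)=Cc1cc(OC)c2c(OC)ccc(OC)c2c1OC.[O-]P(=O)(Cl)Cl | intermediate
5 | 1,4,5,8-tetramethoxynaphthalene-2-carbaldehyde | O=Cc1cc(OC)c2c(OC)ccc(OC)c2c1OC | intermediate
6 | prenyl bromide (1-bromo-3-methylbut-2-ene) | CC(C)=CCBr | starting material
7 | prenylzinc bromide | CC(C)=CC[Zn]Br | intermediate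
8 | (±)-2,2-dimethyl-1-(1,4,5,8-tetramethoxynaphthalen-2-yl)but-3-en-1-ol (racemic) | C=CC(C)(C)C(O)c1cc(OC)c2c(OC)ccc(OC)c2c1OC | intermediate
9 | 2,2-dimethyl-1-(1,4,5,8-tetramethoxynaphthalen-2-yl)but-3-en-1-one | C=CC(C)(C)C(=O)c1cc(OC)c2c(OC)ccc(OC)c2c1OC | intermediate
10 | 4-(9-borabicyclo[3.3.1]nonan-9-yl)-2,2-dimethyl-1-(1,4,5,8-tetramethoxynaphthalen-2-yl)butan-1-one | O=C(c1cc(OC)c2c(OC)ccc(OC)c2c1OC)C(C)(C)CCB1C2CCCC1CCC2 | intermediate
11 | 4-hydroxy-2,2-dimethyl-1-(1,4,5,8-tetramethoxynaphthalen-2-yl)butan-1-one | OCCC(C)(C)C(=O)c1cc(OC)c2c(OC)ccc(OC)c2c1OC | intermediate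
12 | 4-iodo-2,2-dimethyl-1-(1,4,5,8-tetramethoxynaphthalen-2-yl)butan-1-one | ICCC(C)(C)C(=O)c1cc(OC)c2c(OC)ccc(OC)c2c1OC | intermediate
13 | [3,3-dimethyl-4-oxo-4-(1,4,5,8-tetramethoxynaphthalen-2-yl)butyl]lithium | [Li]CCC(C)(C)C(=O)c1cc(OC)c2c(OC)ccc(OC)c2c1OC | intermediate
14 | (±)-2,2-dimethyl-1-(1,4,5,8-tetramethoxynaphthalen-2-yl)cyclobutan-1-ol (racemic) | OC1(c2cc(OC)c3c(OC)ccc(OC)c3c2OC)CCC1(C)C | intermediate
15 | (R)-2,2-dimethyl-1-(1,4,5,8-tetramethoxynaphthalen-2-yl)cyclobutan-1-ol | O[C@]1(c2cc(OC)c3c(OC)ccc(OC)c3c2OC)CCC1(C)C | intermediate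
16 | angelic anhydride [(Z)-2-methylbut-2-enoic anhydride] | C/C=C(/C)C(=O)OC(=O)/C(C)=C\C | starting material
17 | potassium (R)-2,2-dimethyl-1-(1,4,5,8-tetramethoxynaphthalen-2-yl)cyclobutan-1-olate | [K+].[O-][C@]1(c2cc(OC)c3c(OC)ccc(OC)c3c2OC)CCC1(C)C | intermediate
18 | (R)-2,2-dimethyl-1-(1,4,5,8-tetramethoxynaphthalen-2-yl)cyclobutyl (Z)-2-methylbut-2-enoate | C/C=C(/C)C(=O)O[C@]1(c2cc(OC)c3c(OC)ccc(OC)c3c2OC)CCC1(C)C | intermediate
19 | (R)-1-(1,4-dimethoxy-5,8-dioxo-5,8-dihydronaphthalen-2-yl)-2,2-dimethylcyclobutyl (Z)-2-methylbut-2-enoate | C/C=C(/C)C(=O)O[C@]1(c2cc(OC)c3C(=O)C=CC(=O)c3c2OC)CCC1(C)C | intermediate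
20 | (R)-1-(5,8-dimethoxy-1,4-dioxo-1,4-dihydronaphthalen-2-yl)-2,2-dimethylcyclobutyl (Z)-2-methylbut-2-enoate | C/C=C(/C)C(=O)O[C@]1(C2=CC(=O)c3c(OC)ccc(OC)c3C2=O)CCC1(C)C | intermediate
21 | (R)-2,2-dimethyl-1-(1,4,5,8-tetraoxo-1,4,5,8-tetrahydronaphthalen-2-yl)cyclobutyl (Z)-2-methylbut-2-enoate | C/C=C(/C)C(=O)O[C@]1(C2=CC(=O)C3=C(C2=O)C(=O)C=CC3=O)CCC1(C)C | intermediate
22 | (R)-1-(5,8-dihydroxy-1,4-dioxo-1,4-dihydronaphthalen-2-yl)-2,2-dimethylcyclobutyl (Z)-2-methylbut-2-enoate | C/C=C(/C)C(=O)O[C@]1(C2=CC(=O)c3c(O)ccc(O)c3C2=O)CCC1(C)C | target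

**Totals and risks**
Total step count: 11. Longest linear sequence: 11 steps (from 1; 6 and 16 are bought).

Steps most likely to fail:

Step 8 (four-membered ring closure). The alkyllithium could instead displace the neighbouring methoxy group on the ring (a six-membered closure), or t-BuLi could attack the ketone. The fallback sets out from 3 and comes back at 14. Monobromination of 3 with NBS gives 2-bromo-1,4,5,8-tetramethoxynaphthalene F1. Bromine–lithium exchange with n-BuLi in THF at −78 °C gives (1,4,5,8-tetramethoxynaphthalen-2-yl)lithium F2. F2 is added to commercial 2,2-dimethylcyclobutanone (CC1(C)CCC1=O), and aqueous quench gives 14. The four-membered ring is then bought ready-made and the aryl–carbinol bond comes from a 1,2-addition instead of a ring closure.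

Step 10 (acylation of a very hindered tertiary alkoxide with retention of the Z geometry). The acyl transfer may stall, or the angelate may isomerise to the tiglate. The fallback sets out from 15 and comes back at 18. The potassium alkoxide of 15 is acylated with the small, highly electrophilic 2-[bis(2,2,2-trifluoroethoxy)phosphoryl]propanoyl chloride. This gives (R)-2,2-dimethyl-1-(1,4,5,8-tetramethoxynaphthalen-2-yl)cyclobutyl 2-[bis(2,2,2-trifluoroethoxy)phosphoryl]propanoate F3 as a mixture of epimers at the phosphonate-bearing carbon. Still–Gennari olefination of F3 with acetaldehyde (KN(SiMe3)2, 18-crown-6, THF, −78 °C) then builds the Z-alkene on the ester and gives 18. The double bond geometry is thus set by a Z-selective olefination, not carried through the acyl transfer.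

Step 11 (unmasking). The tertiary ester may solvolyse in the acidic oxidising medium, or the second oxidative demethylation may be incomplete. The fallback sets out from the crude mixture of 19 and 20 (made from 18 with (NH4)2Ce(NO3)6 as in step 11) and comes back at 22. BCl3 in CH2Cl2 at −78 to 0 °C cleaves the two peri-methoxy groups, each chelated to a quinone carbonyl, and aqueous work-up gives 22 directly. This is a Lewis-acid ether cleavage with no second oxidation and no reduction; it makes no new compound (F0).

Further compounds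
F1 | step 8 | 2-bromo-1,4,5,8-tetramethoxynaphthalene | Brc1cc(OC)c2c(OC)ccc(OC)c2c1OC
F2 | step 8 | (1,4,5,8-tetramethoxynaphthalen-2-yl)lithium | [Li]c1cc(OC)c2c(OC)ccc(OC)c2c1OC
F3 | step 10 | (R)-2,2-dimethyl-1-(1,4,5,8-tetramethoxynaphthalen-2-yl)cyclobutyl 2-[bis(2,2,2-trifluoroethoxy)phosphoryl]propanoate (both epimers at the propanoate α-carbon) | CC(C(=O)O[C@]1(c2cc(OC)c3c(OC)ccc(OC)c3c2OC)CCC1(C)C)P(=O)(OCC(F)(F)F)OCC(F)(F)F
F0 | step 11 | none | none
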